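If theta, beta and eta are to earn their place, we must first decide whether base, stepped from 0.018 mM to 0.057 mM in the red, violet and ochre runs, deserves a ladder or should be left alone while the next change goes elsewhere.

| flask | substrate | partner | base | scavenger | remark | time |
|---|---|---|---|---|---|---|
| red | 1 mM | 0.60 mM | 0.018 mM | 1.5 mM | run made earlier |  |
| violet | 1 mM | 0.60 mM | 0.039 mM | 1.5 mM | run made earlier |  |
| ochre | 1 mM | 0.60 mM | 0.057 mM | 1.5 mM | run made earlier |  |
| theta | 1.0 mM | 0.600 mM | 0.0200 mM | 1.50 mM |  | 8.0 min |
| beta | 1.0 mM | 0.600 mM | 0.0400 mM | 1.50 mM |  | 8.0 min |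
| eta | 1.0 mM | 0.600 mM | 0.0800 mM | 1.50 mM |  | 8.0 min |

- red (time / min: substrate / %, target / %): 0.500: 96.3, 4.2; 1.33: 90.0, 9.4; 2.50: 83.8, 16.4; 4.00: 77.0, 22.4; 6.00: 69.8, 29.7
- violet (time / min: substrate / %, target / %): 0.500: 97.0, 4.4; 1.33: 90.4, 10.2; 2.50: 83.9, 15.6; 4.00: 76.8, 22.5; 6.00: 70.9, 28.7
- ochre (time / min: substrate / %, target / %): 1.00: 92.7, 7.4; 2.50: 83.9, 15.8; 3.00: 82.1, 17.8; 5.00: 74.0, 25.5; 6.00: 70.3, 29.5

(each reading ± 0.5 percentage points)



- part of the substrate that has reacted at the end, theta
- part of the substrate that has reacted at the end, beta
- part of the substrate that has reacted at the end, eta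
- what raising the concentration of base from its lowest to its highest value here does to the part of the substrate that has reacted (changes below 5 percentage points count as none) (it falls / it rises / no change)

Target tracks the substrate lost, so we take partner, the limiting reagent, as used one for one with substrate; its fraction left then follows from the substrate reading. If the rate is first order in each, the gap, the log10 of substrate fraction over partner fraction, climbs straight with time, and its slope grows with the substrate excess in mM.

At 6.00 min the gap reads 0.148 in red, 0.139 in violet and 0.144 in ochre. Violet, with the middle base, reads lowest, so the order doesn't follow base. Ochre's slope is 0.0238 min⁻¹ at 2.50 min and 0.0239 min⁻¹ at 6.00 min, so the line is straight.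

The mean climb per minute and per mM of excess is the gap rate, 0.0598 mM⁻¹ min⁻¹. Over 8.0 min it gives a gap of 0.191, a ratio of 1.55, and 34.8% reacted. We commit to that for theta, beta and eta alike, though eta's base lies beyond ochre's. Base stays as it is; the next change goes to partner.

The forecast says 35%, 35% and 35%, trend no change, on the ground “so the rate is zero order in base here”.

The flasks give 34.6%, 34.5% and 34.3%, a change of −0.21 percentage points, so no change.

    substrate + partner + released group → target + 2 released group (k = 86800 M⁻² s⁻¹)
    substrate + partner → target + released group (k = 2.03 M⁻¹ s⁻¹)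
    base + released group ⇌ salt, settled at all times (K = 1.65 × 10⁶ M⁻¹)
    substrate + released group ⇌ idle adduct, settled at all times (K = 564 M⁻¹)
    scavenger + released group → scavenged by-product (k = 247 M⁻¹ s⁻¹)
    2 substrate → self-condensation product (k = 0.00738 M⁻¹ s⁻¹)

In eta at 2.78 min, released group has a half-life of 2.0 s against scavenger, while partner has 6.9 min by the direct step from substrate and partner. At that moment the direct step uses substrate 9.6 times as fast as the step needing released group. Eta's final fractions give a gap of 0.178, against 0.191 from the gap rate. For eta with 2.4 mM of partner, the gap rate gives a gap of −0.669, a ratio of 0.214 and 86.3% reacted, and that flask gives 89.1%.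

The earlier runs and the new flask were computed for substances that don't exist; noise was put on by code.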